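**Strategy.** The heterocyclic ring (N2, C1, C3, C4, C4a, C8a; isoquinoline numbering) minus its nitrogen is the five-membered ring of a 2-methylindan-1-one, whose C2 stereocentre is the future C3. The key step, a Schmidt reaction, inserts nitrogen into the C1–C2 bond of (S)-4-bromo-5,7-dimethoxy-2-methylindan-1-one: the carbocycle grows to the six-membered lactam, C3 keeps its configuration and C1 stays at the acyl level. It exploits the ortho,para-dimethoxyaryl ketone at C8a–C1 and the secondary carbon C3. The indanone comes from an Evans alkylation and a Friedel–Crafts closure; Suzuki coupling at C5, C1 methylation and a trans-selective imine reduction complete the route.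

Key step: step 5

Assumption: the structure defines C1 and C3 (both S) but not the sense of the hindered C5–C1' biaryl axis; the route fixes (1S,3S) and is expected to give both rotamers about that axis, which are stable atropo-diastereomers of 21, 23 and 24 and would be separated at the end by chromatography (either one fits the given structure).

**Route**

Step 1
Reactants: 1 (R)-4-benzyl-3-propanoyl-1,3-oxazolidin-2-one; 2 3,5-dimethoxybenzyl bromide
Product: 4 (R)-4-benzyl-3-[(S)-3-(3,5-dimethoxyphenyl)-2-methylpropanoyl]-1,3-oxazolidin-2-one, via sodium Z-enolate 3 (not isolated)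
Conditions: NaN(SiMe3)2, THF, −78 °C; then 2, −78 → −20 °C
Reagents that add atoms: none
Why: Evans asymmetric alkylation, in which the chelated sodium Z-enolate should be benzylated on the face opposite the C4 benzyl group of the (R)-auxiliary, setting the new α-stereocentre as S.

Step 2
Reactants: 4 (R)-4-benzyl-3-[(S)-3-(3,5-dimethoxyphenyl)-2-methylpropanoyl]-1,3-oxazolidin-2-one
Product: 5 (R)-4-benzyl-3-[(S)-3-(2-bromo-3,5-dimethoxyphenyl)-2-methylpropanoyl]-1,3-oxazolidin-2-one
Conditions: NBS (1.0 equiv), MeCN, 0 °C
Reagents that add atoms: N-bromosuccinimide, O=C1CCC(=O)N1Br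
Why: Electrophilic aromatic bromination, expected at the position ortho to the alkyl chain and para to a methoxy group in preference to the position flanked by both methoxy groups, as is usual for 1-alkyl-3,5-dimethoxybenzenes.

Step 3
Reactants: 5 (R)-4-benzyl-3-[(S)-3-(2-bromo-3,5-dimethoxyphenyl)-2-methylpropanoyl]-1,3-oxazolidin-2-one
Product: 7 (S)-3-(2-bromo-3,5-dimethoxyphenyl)-2-methylpropanoic acid, via lithium peroxycarboxylate 6 (not isolated)
Conditions: LiOH, H2O2, THF/H2O, 0 °C; then aq. Na2SO3; then aq. HCl
Reagents that add atoms: hydrogen peroxide, OO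
Why: Hydroperoxide cleavage of the N-acyl oxazolidinone (removal of the Evans auxiliary), in which LiOOH attacks the exocyclic carbonyl and the weakly basic medium should leave the α-stereocentre untouched.

Step 4
Reactants: 7 (S)-3-(2-bromo-3,5-dimethoxyphenyl)-2-methylpropanoic acid
Product: 9 (S)-4-bromo-5,7-dimethoxy-2-methyl-2,3-dihydro-1H-inden-1-one, via mixed trifluoroacetic anhydride 8 (not isolated)
Conditions: (CF3CO)2O, CF3CO2H, CH2Cl2, 0 °C → rt
Reagents that add atoms: none
Why: Intramolecular Friedel–Crafts acylation through the mixed anhydride, which should close the five-membered ring at the only free ortho position (activated ortho and para by the two methoxy groups) under base-free conditions that spare the α-stereocentre.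

Step 5
Reactants: 9 (S)-4-bromo-5,7-dimethoxy-2-methyl-2,3-dihydro-1H-inden-1-one
Product: 10 (S)-5-bromo-6,8-dimethoxy-3-methyl-3,4-dihydroisoquinolin-1(2H)-one
Conditions: NaN3, MeSO3H, CH2Cl2, 0 °C → rt
Reagents that add atoms: sodium azide, [N-]=[N+]=[N-].[Na+]; water, O
Why: Schmidt reaction: HN3 (from NaN3 and MeSO3H) adds to the protonated ketone at C1, the azidohydrin loses water to an iminodiazonium ion, and the secondary carbon C2 shifts from C1 to nitrogen as N2 leaves, after which water captures the cyclic cation and the lactam forms. The closest known reaction type is the Schmidt ring enlargement of 1-indanones to 3,4-dihydroisoquinolin-1(2H)-ones in MeSO3H/CH2Cl2. No ring is closed by cyclisation: the five-membered carbocycle (C1, C2, C3, C3a, C7a of 9) becomes the six-membered lactam by insertion of one nitrogen atom into its C1–C2 bond through a 1,2-shift. No new stereocentre is formed, and the migrating carbon keeps its configuration, so (S)-C2 of 9 should become (S)-C3 of 10. The step needs alkyl rather than aryl migration and no enolisation of the ketone; the first is secured by the methoxy group para to the carbonyl (supported by the ortho one), which in benzo-fused ketones directs the alkyl carbon to migrate, and by the better migratory aptitude of a secondary carbon. The second is secured by working at 0 °C on a ketone that is a vinylogous ester and therefore enolises slowly.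

Step 6
Reactants: 11 N,N-diethyl-2-methoxybenzamide; 12 3-bromo-2-methylprop-1-ene
Product: 15 N,N-diethyl-2-methoxy-6-(2-methylprop-2-en-1-yl)benzamide, via aryllithium 13 (not isolated), via arylmagnesium bromide 14 (not isolated)
Conditions: s-BuLi, TMEDA, THF, −78 °C; MgBr2·OEt2; then 12, −78 °C → rt
Reagents that add atoms: none
Why: Amide-directed ortho-metalation (the diethylamide outranks methoxy as directing group, so the position ortho to the amide is lithiated), followed by transmetalation to magnesium and allylation of the aryl Grignard reagent.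

Step 7
Reactants: 15 N,N-diethyl-2-methoxy-6-(2-methylprop-2-en-1-yl)benzamide
Product: 16 8-methoxy-3-methylnaphthalen-1-ol
Conditions: LiN(i-Pr)2 (2.2 equiv), THF, −78 °C → rt; aq. HCl
Reagents that add atoms: none
Why: Anionic ring annulation of an o-allylbenzamide, in which the benzylic-allylic anion attacks the amide carbonyl through its terminal carbon (6-exo-trig), diethylamide is expelled and the dienone tautomerises to the naphthol.

Step 8
Reactants: 16 8-methoxy-3-methylnaphthalen-1-ol
Product: 17 1,8-dimethoxy-3-methylnaphthalene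
Conditions: MeI, K2CO3, DMF, 50 °C
Reagents that add atoms: iodomethane, CI
Why: Williamson O-methylation of the naphthol.

Step 9
Reactants: 17 1,8-dimethoxy-3-methylnaphthalene
Product: 18 1-bromo-4,5-dimethoxy-2-methylnaphthalene
Conditions: NBS (1.0 equiv), MeCN, 0 °C
Reagents that add atoms: N-bromosuccinimide, O=C1CCC(=O)N1Br
Why: Electrophilic aromatic bromination, expected at the α-position that is para to the C1 methoxy group and ortho to the methyl group, the most activated site of 17.

Step 10
Reactants: 18 1-bromo-4,5-dimethoxy-2-methylnaphthalene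
Product: 20 (4,5-dimethoxy-2-methylnaphthalen-1-yl)boronic acid, via naphthyllithium 19 (not isolated)
Conditions: n-BuLi, THF, −78 °C; B(OMe)3, −78 °C → rt; aq. HCl
Reagents that add atoms: trimethyl borate, COB(OC)OC; water, O
Why: Bromine–lithium exchange and borylation of the aryllithium with trimethyl borate, followed by hydrolysis of the boronate.

Step 11
Reactants: 10 (S)-5-bromo-6,8-dimethoxy-3-methyl-3,4-dihydroisoquinolin-1(2H)-one; 20 (4,5-dimethoxy-2-methylnaphthalen-1-yl)boronic acid
Product: 21 (S)-5-(4,5-dimethoxy-2-methylnaphthalen-1-yl)-6,8-dimethoxy-3-methyl-3,4-dihydroisoquinolin-1(2H)-one (both rotamers about the C5–C1' axis)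
Conditions: Pd(OAc)2, SPhos, K3PO4, toluene/H2O, 100 °C
Reagents that add atoms: none
Why: Suzuki–Miyaura coupling with the bulky, electron-rich dialkylbiarylphosphine SPhos, a ligand class suited to tetra-ortho-substituted biaryls, while the neutral lactam N–H and the C3 stereocentre should be inert to the aqueous base.

Step 12
Reactants: 21 (S)-5-(4,5-dimethoxy-2-methylnaphthalen-1-yl)-6,8-dimethoxy-3-methyl-3,4-dihydroisoquinolin-1(2H)-one
Product: 23 (S)-5-(4,5-dimethoxy-2-methylnaphthalen-1-yl)-6,8-dimethoxy-1,3-dimethyl-3,4-dihydroisoquinoline, via N-silyl lactam 22 (not isolated)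
Conditions: Me3SiCl, Et3N, CH2Cl2, rt; filtration and solvent switch; then MeLi, Et2O, −20 → 0 °C; aq. NH4Cl
Reagents that add atoms: methyllithium, [Li]C
Why: Addition of an alkyllithium to an N-silyl lactam to give a cyclic ketimine, in which MeLi adds to the carbonyl (no α-hydrogen on the aryl side to enolise), silicon moves from nitrogen to oxygen and loss of lithium trimethylsilanolate leaves the C1=N bond without opening the ring.

Step 13
Reactants: 23 (S)-5-(4,5-dimethoxy-2-methylnaphthalen-1-yl)-6,8-dimethoxy-1,3-dimethyl-3,4-dihydroisoquinoline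
Product: 24 (1S,3S)-5-(4,5-dimethoxy-2-methylnaphthalen-1-yl)-6,8-dimethoxy-1,3-dimethyl-1,2,3,4-tetrahydroisoquinoline
Conditions: LiAlH4, AlMe3, THF, −78 → 0 °C
Reagents that add atoms: none
Why: Diastereoselective hydride reduction of the cyclic ketimine, in which AlMe3 bound to nitrogen forces the C3 methyl group pseudo-axial and pseudo-axial hydride delivery should give the 1,3-trans amine, so that (S)-C3 sets C1 as S (this reagent pair is the established trans-selective one for 1,3-dimethyl-3,4-dihydroisoquinolines, whereas NaBH4 favours cis).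

**Compound list**

1 | (R)-4-benzyl-3-propanoyl-1,3-oxazolidin-2-one | CCC(=O)N1[C@H](Cc2ccccc2)COC1=O | starting material
2 | 3,5-dimethoxybenzyl bromide | COc1cc(CBr)cc(OC)c1 | starting material
3 | sodium (Z)-1-[(R)-4-benzyl-2-oxo-1,3-oxazolidin-3-yl]prop-1-en-1-olate (formed in the flask) | C/C=C(\[O-])N1[C@H](Cc2ccccc2)COC1=O.[Na+] | intermediate
4 | (R)-4-benzyl-3-[(S)-3-(3,5-dimethoxyphenyl)-2-methylpropanoyl]-1,3-oxazolidin-2-one | COc1cc(C[C@H](C)C(=O)N2[C@H](Cc3ccccc3)COC2=O)cc(OC)c1 | intermediate
5 | (R)-4-benzyl-3-[(S)-3-(2-bromo-3,5-dimethoxyphenyl)-2-methylpropanoyl]-1,3-oxazolidin-2-one | COc1cc(OC)c(Br)c(C[C@H](C)C(=O)N2[C@H](Cc3ccccc3)COC2=O)c1 | intermediate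
6 | lithium (S)-3-(2-bromo-3,5-dimethoxyphenyl)-2-methylpropaneperoxoate (formed in the flask) | COc1cc(OC)c(Br)c(C[C@H](C)C(=O)O[O-])c1.[Li+] | intermediate
7 | (S)-3-(2-bromo-3,5-dimethoxyphenyl)-2-methylpropanoic acid | COc1cc(OC)c(Br)c(C[C@H](C)C(=O)O)c1 | intermediate
8 | (S)-3-(2-bromo-3,5-dimethoxyphenyl)-2-methylpropanoic trifluoroacetic anhydride (formed in the flask) | COc1cc(OC)c(Br)c(C[C@H](C)C(=O)OC(=O)C(F)(F)F)c1 | intermediate
9 | (S)-4-bromo-5,7-dimethoxy-2-methyl-2,3-dihydro-1H-inden-1-one | COc1cc(OC)c2c(c1Br)C[C@H](C)C2=O | intermediate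
10 | (S)-5-bromo-6,8-dimethoxy-3-methyl-3,4-dihydroisoquinolin-1(2H)-one | COc1cc(OC)c2c(c1Br)C[C@H](C)NC2=O | intermediate
11 | N,N-diethyl-2-methoxybenzamide | CCN(CC)C(=O)c1ccccc1OC | starting material
12 | 3-bromo-2-methylprop-1-ene | CC(=C)CBr | starting material
13 | [2-(diethylcarbamoyl)-3-methoxyphenyl]lithium (formed in the flask) | CCN(CC)C(=O)c1c([Li])cccc1OC | intermediate
14 | [2-(diethylcarbamoyl)-3-methoxyphenyl]magnesium bromide (formed in the flask) | CCN(CC)C(=O)c1c([Mg]Br)cccc1OC | intermediate
15 | N,N-diethyl-2-methoxy-6-(2-methylprop-2-en-1-yl)benzamide | CCN(CC)C(=O)c1c(CC(C)=C)cccc1OC | intermediate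
16 | 8-methoxy-3-methylnaphthalen-1-ol | COc1cccc2cc(C)cc(O)c12 | intermediate
17 | 1,8-dimethoxy-3-methylnaphthalene | COc1cc(C)cc2cccc(OC)c12 | intermediate
18 | 1-bromo-4,5-dimethoxy-2-methylnaphthalene | COc1cc(C)c(Br)c2cccc(OC)c12 | intermediate
19 | (4,5-dimethoxy-2-methylnaphthalen-1-yl)lithium (formed in the flask) | COc1cc(C)c([Li])c2cccc(OC)c12 | intermediate
20 | (4,5-dimethoxy-2-methylnaphthalen-1-yl)boronic acid | COc1cc(C)c(B(O)O)c2cccc(OC)c12 | intermediate
21 | (S)-5-(4,5-dimethoxy-2-methylnaphthalen-1-yl)-6,8-dimethoxy-3-methyl-3,4-dihydroisoquinolin-1(2H)-one | COc1cc(OC)c2c(c1-c1c(C)cc(OC)c3c(OC)cccc13)C[C@H](C)NC2=O | intermediate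
22 | (S)-5-(4,5-dimethoxy-2-methylnaphthalen-1-yl)-6,8-dimethoxy-3-methyl-2-(trimethylsilyl)-3,4-dihydroisoquinolin-1(2H)-one (formed in the flask) | COc1cc(OC)c2c(c1-c1c(C)cc(OC)c3c(OC)cccc13)C[C@H](C)N([Si](C)(C)C)C2=O | intermediate
23 | (S)-5-(4,5-dimethoxy-2-methylnaphthalen-1-yl)-6,8-dimethoxy-1,3-dimethyl-3,4-dihydroisoquinoline | COc1cc(OC)c2c(c1-c1c(C)cc(OC)c3c(OC)cccc13)C[C@H](C)N=C2C | intermediate
24 | (1S,3S)-5-(4,5-dimethoxy-2-methylnaphthalen-1-yl)-6,8-dimethoxy-1,3-dimethyl-1,2,3,4-tetrahydroisoquinoline | COc1cc(OC)c2c(c1-c1c(C)cc(OC)c3c(OC)cccc13)C[C@H](C)N[C@H]2C | target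

**Summary**

Total step count: 13.

Longest linear sequence: 8 steps (steps 1–5 and 11–13 from 1 and 2; the branch through steps 6–10 and 11–13 is of the same length).

**Steps most likely to fail**

Step 5. The aryl carbon may migrate in competition with C2, which would lead to the quinolin-2-one ring system, and the strong acid may enolise the ketone before nitrogen insertion and erode the configuration at C2. The fallback sets out from 9 and comes back at 10, and it is still a one-atom ring enlargement. Ketone 9 would be condensed with NH2OH·HCl and NaOAc in EtOH under buffered conditions, and the oxime isomers separated. The isomer with the hydroxyl group syn to the arene, (S,Z)-4-bromo-5,7-dimethoxy-2-methyl-2,3-dihydro-1H-inden-1-one oxime F1, is carried on, while the other isomer is returned to the equilibrium. Tosylation (TsCl, pyridine, 0 °C) should give the oxime O-tosylate F2. A Beckmann rearrangement of F2 on basic alumina or in aqueous THF with NaHCO3 is stereospecific, so the carbon anti to the leaving group (C2) should migrate with retention and give 10. Here the regiochemistry rests on oxime geometry instead of migratory aptitude, and no strong acid is present.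

Step 11. Transmetalation and reductive elimination at the tetra-ortho-substituted axis may be slow enough for protodeboronation of the electron-rich, hindered boronic acid to consume the nucleophile. The fallback sets out from 18 (with 10) and comes back at 21. Bromide 18 would be lithiated (n-BuLi, THF, −78 °C) and transmetalated with ZnCl2 to (4,5-dimethoxy-2-methylnaphthalen-1-yl)zinc chloride F3. This would be used in excess in a Negishi coupling with 10 (Pd(OAc)2, RuPhos, THF/NMP, 60 °C). The organozinc transmetalates faster and cannot be lost by protodeboronation.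

Step 12. MeLi may attack silicon instead of the carbonyl carbon, or add only sluggishly to the electron-rich lactam carbonyl flanked by the C8 methoxy group, so that the lactam is returned. The fallback sets out from 21 and comes back at 23. Lactam 21 would be converted with POCl3 (toluene, 80 °C) into the cyclic imidoyl chloride (S)-1-chloro-5-(4,5-dimethoxy-2-methylnaphthalen-1-yl)-6,8-dimethoxy-3-methyl-3,4-dihydroisoquinoline F4. Methylation of F4 by cross-coupling with MeMgBr and catalytic Fe(acac)3 (THF/NMP, 0 °C) should give 23. The C1–CH3 bond is then formed by coupling at an activated C–Cl bond instead of by carbonyl addition.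

**Further compounds**

F1 | step 5 | (S,Z)-4-bromo-5,7-dimethoxy-2-methyl-2,3-dihydro-1H-inden-1-one oxime | COc1cc(OC)c2c(c1Br)C[C@H](C)/C2=N/O
F2 | step 5 | (S,Z)-4-bromo-5,7-dimethoxy-2-methyl-2,3-dihydro-1H-inden-1-one O-(4-methylbenzenesulfonyl)oxime | COc1cc(OC)c2c(c1Br)C[C@H](C)/C2=N/OS(=O)(=O)c1ccc(C)cc1
F3 | step 11 | (4,5-dimethoxy-2-methylnaphthalen-1-yl)zinc chloride | COc1cc(C)c([Zn]Cl)c2cccc(OC)c12
F4 | step 12 | (S)-1-chloro-5-(4,5-dimethoxy-2-methylnaphthalen-1-yl)-6,8-dimethoxy-3-methyl-3,4-dihydroisoquinoline | COc1cc(OC)c2c(c1-c1c(C)cc(OC)c3c(OC)cccc13)C[C@H](C)N=C2Cl
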